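Ring B (C5–C6–C7–C8–C9–C10) is disconnected as a cyclohexene: the diene C7=C8–C9=C10 and the vinyl group C5=C6, joined through C1–C4, make the target an intramolecular Diels–Alder adduct. One thermal cycloaddition of an acyclic 1,7,9-decatriene closes rings A and B by forming C6–C7 and C5–C10, and sets C5, C7 and C10 (C9 on the following protonation). It exploits the sp2 carbon C8 (carried as a silyl enol ether, later the exocyclic methylene), the C7 acetoxy group (a Z-enol acetate terminus) and the quaternary C4 in the tether as the only stereocontrol. The precursor is an (S)-α-methyl-α-vinyl ester carrying a fully substituted 1-acetoxy-2-silyloxy diene with the side chain attached.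

Key step: step 12

Remark: the target is of the normal labdane series (4S; 5α-H; 9α-H; 10β-CH3; 7α-OAc; 12E); labdane atom numbers are used throughout, and the ligand enantiomer in step 2 is taken to be the one that gives (S)-6.

Step 1
Reactants: 1 tert-butyl methacrylate; 2 diethyl prop-2-en-1-yl phosphate
Product: 3 tert-butyl (2E)-4-[(diethoxyphosphoryl)oxy]-2-methylbut-2-enoate
Conditions: second-generation Grubbs catalyst (3 mol %), 1 (5 equiv), CH2Cl2, 40 °C
Reagents that add atoms: none
Why: Olefin cross-metathesis between a 1,1-disubstituted acrylate and a terminal allylic olefin is cross-selective and should give the trisubstituted (E)-enoate under thermodynamic control.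

Step 2
Reactants: 3 tert-butyl (2E)-4-[(diethoxyphosphoryl)oxy]-2-methylbut-2-enoate; 4 ethyl 4-iodobutanoate
Product: 6 1-tert-butyl 6-ethyl (2S)-2-ethenyl-2-methylhexanedioate, via bis(4-ethoxy-4-oxobutyl)zinc 5 (not isolated)
Conditions: 4, Et2Zn, copper iodide CuI (cat.), neat, 50 °C, then volatiles removed in vacuo; (CuOTf)2·C6H6 (5 mol %), chiral pyridyl peptide Schiff-base ligand (10 mol %), 3, THF, −15 °C; aq HCl work-up
Reagents that add atoms: diethylzinc, CC[Zn]CC (zinc is retained only in 5)
Why: Copper-catalysed enantioselective SN2' allylic alkylation of a γ-phosphoryloxy α-methyl enoate by a dialkylzinc (made here by iodine–zinc exchange) delivers the alkyl group to the α-carbon with allylic transposition, so the chiral copper–ligand complex sets the quaternary C4 centre (S) and unveils the C5=C6 vinyl group.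

Step 3
Reactants: 6 1-tert-butyl 6-ethyl (2S)-2-ethenyl-2-methylhexanedioate; 7 methyl acetate
Product: 8 1-tert-butyl 8-methyl (2S)-2-ethenyl-2-methyl-6-oxooctanedioate
Conditions: LiN(SiMe3)2 (3 equiv), 7 (3 equiv), THF, −78 °C; then 6, −78 to −30 °C; AcOH quench
Reagents that add atoms: none
Why: Crossed Claisen condensation: the preformed lithium enolate of methyl acetate acylates the unhindered ethyl ester to give the β-keto ester (C8–C10), while the α-quaternary tert-butyl ester is too shielded to react.

Step 4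
Reactants: 9 (2E)-3-methylpent-2-en-4-yn-1-ol
Product: 10 (2E)-3-methylpenta-2,4-dien-1-ol
Conditions: H2 (1 atm), Pd/CaCO3 poisoned with Pb(OAc)2, quinoline, EtOAc, 0 °C
Reagents that add atoms: none
Why: Lindlar semi-hydrogenation reduces the terminal alkyne of the conjugated enyne to a vinyl group and leaves the (E)-trisubstituted alkene unchanged.

Step 5
Reactants: 10 (2E)-3-methylpenta-2,4-dien-1-ol
Product: 11 (2E)-1-bromo-3-methylpenta-2,4-diene
Conditions: PBr3 (0.4 equiv), pyridine (cat.), Et2O, −20 to 0 °C; used at once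
Reagents that add atoms: phosphorus tribromide, BrP(Br)Br
Why: Bromination of the primary allylic alcohol with PBr3 at low temperature proceeds by SN2 displacement of the phosphite ester and should keep the (E)-diene geometry.

Step 6
Reactants: 8 1-tert-butyl 8-methyl (2S)-2-ethenyl-2-methyl-6-oxooctanedioate; 11 (2E)-1-bromo-3-methylpenta-2,4-diene
Product: 12 1-tert-butyl 8-methyl (2S)-2-ethenyl-2-methyl-7-[(2E)-3-methylpenta-2,4-dien-1-yl]-6-oxooctanedioate (both C7 epimers)
Conditions: NaH, THF, 0 °C; then 11, 0 °C to rt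
Reagents that add atoms: none
Why: C-Alkylation of the β-keto ester sodium enolate with the primary allylic bromide attaches the C11–C16 side chain to C9, whose configuration is irrelevant because C9 becomes sp2 in the next step.

Step 7
Reactants: 12 1-tert-butyl 8-methyl (2S)-2-ethenyl-2-methyl-7-[(2E)-3-methylpenta-2,4-dien-1-yl]-6-oxooctanedioate
Product: 13 1-tert-butyl 8-methyl (2S,6Z)-2-ethenyl-2-methyl-7-[(2E)-3-methylpenta-2,4-dien-1-yl]-6-[(trifluoromethanesulfonyl)oxy]oct-6-enedioate
Conditions: NaH, CH2Cl2, 0 °C; Tf2O, −78 to 0 °C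
Reagents that add atoms: trifluoromethanesulfonic anhydride, O=S(=O)(OS(=O)(=O)C(F)(F)F)C(F)(F)F
Why: O-Triflation of the chelated, U-shaped sodium enolate of the β-keto ester should give the (Z)-enol triflate with the triflate cis to the ester.

Step 8
Reactants: 13 1-tert-butyl 8-methyl (2S,6Z)-2-ethenyl-2-methyl-7-[(2E)-3-methylpenta-2,4-dien-1-yl]-6-[(trifluoromethanesulfonyl)oxy]oct-6-enedioate
Product: 14 1-tert-butyl 8-methyl (2S,6E)-2-ethenyl-2,6-dimethyl-7-[(2E)-3-methylpenta-2,4-dien-1-yl]oct-6-enedioate
Conditions: Me2CuLi (from CuI and MeLi), THF, −78 to −20 °C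
Reagents that add atoms: lithium dimethylcuprate, [Li+].C[Cu-]C
Why: Cuprate substitution of a β-(triflyloxy)acrylate runs by addition–elimination with retention, so the C20 methyl ends up cis to the C8 carbonyl and the tether cis to the side chain in the tetrasubstituted C9=C10 alkene.

Step 9
Reactants: 14 1-tert-butyl 8-methyl (2S,6E)-2-ethenyl-2,6-dimethyl-7-[(2E)-3-methylpenta-2,4-dien-1-yl]oct-6-enedioate
Product: 15 tert-butyl (2S,6E)-9-chloro-2-ethenyl-2,6-dimethyl-7-[(2E)-3-methylpenta-2,4-dien-1-yl]-8-oxonon-6-enoate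
Conditions: ICH2Cl, MeLi, THF, −78 °C; NH4Cl quench at −78 °C
Reagents that add atoms: chloroiodomethane, ClCI
Why: Homologation of an ester with chloromethyllithium generated in situ (the tetrahedral adduct is stable at −78 °C and collapses to the chloromethyl ketone only on quench) adds C7, and the α-quaternary tert-butyl ester is too hindered to compete.

Step 10
Reactants: 15 tert-butyl (2S,6E)-9-chloro-2-ethenyl-2,6-dimethyl-7-[(2E)-3-methylpenta-2,4-dien-1-yl]-8-oxonon-6-enoate
Product: 16 tert-butyl (2S,6E)-9-acetoxy-2-ethenyl-2,6-dimethyl-7-[(2E)-3-methylpenta-2,4-dien-1-yl]-8-oxonon-6-enoate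
Conditions: CsOAc, DMF, rt
Reagents that add atoms: caesium acetate, CC(=O)[O-].[Cs+]
Why: SN2 displacement of the activated α-chloro ketone by acetate installs the C7 acetoxy group of the target.

Step 11
Reactants: 16 tert-butyl (2S,6E)-9-acetoxy-2-ethenyl-2,6-dimethyl-7-[(2E)-3-methylpenta-2,4-dien-1-yl]-8-oxonon-6-enoate
Product: 17 tert-butyl (2S,6E,8Z)-9-acetoxy-8-[(tert-butyldimethylsilyl)oxy]-2-ethenyl-2,6-dimethyl-7-[(2E)-3-methylpenta-2,4-dien-1-yl]nona-6,8-dienoate
Conditions: TBSOTf, Et3N, CH2Cl2, −78 to 0 °C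
Reagents that add atoms: tert-butyldimethylsilyl trifluoromethanesulfonate, CC(C)(C)[Si](C)(C)OS(=O)(=O)C(F)(F)F
Why: Soft enolisation with a silyl triflate and an amine removes the acetoxy-activated C7 proton and should give the thermodynamically preferred (Z)-silyl enol ether, a 1-acetoxy-2-silyloxy diene with the acetoxy group on the outside.

Step 12
Reactants: 17 tert-butyl (2S,6E,8Z)-9-acetoxy-8-[(tert-butyldimethylsilyl)oxy]-2-ethenyl-2,6-dimethyl-7-[(2E)-3-methylpenta-2,4-dien-1-yl]nona-6,8-dienoate
Product: 19 tert-butyl 7α-acetoxy-8-oxo-17-norlabda-12E,14-dien-19-oate, via silyl enol ether cycloadduct 18 (not isolated)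
Conditions: PhMe (5 mM), BHT, Et3N (trace), sealed tube, 185 °C; then HF·pyridine, pyridine, THF, 0 °C
Reagents that add atoms: none
Why: A concerted, thermally allowed [4+2] cycloaddition (type-1 intramolecular Diels–Alder reaction of a 1,7,9-decatriene; closest known type: thermal cyclisation of 2-silyloxy dienes onto unactivated tethered alkenes) joins the diene C7=C8–C9=C10 to the vinyl group C5=C6, forming C6–C7 and C5–C10 and leaving the C8=C9 silyl enol ether. Ring B closes as the cyclohexene of the cycloaddition (boat-like array of the six reacting carbons) and ring A closes through C5–C10 with the four-carbon tether C1–C4 in a chair and exo to the diene, which gives the trans ring fusion; the C9 side chain acts as a steric directing group that clashes with an endo tether and so disfavours the cis-fused transition state. C7 and C10 are fixed relative to each other by the diene geometry (acetoxy and tether both outside, C20 methyl inside, suprafacial addition), which places 7α-OAc trans to the 10β-methyl, and C5 follows from the exo-tether mode. The absolute sense comes from C4: in the chair tether the flat ester takes the pseudoaxial site syn to the inside C10 methyl while the C4 methyl stays pseudoequatorial, avoiding a methyl/methyl syn-pentane contact, so the (S) centre should select the diene face that leads to the normal labdane series. The step needs chemoselectivity for the tethered vinyl group over the side-chain diene and over a [1,5]-hydrogen shift from the inside methyl, which the short tether with its quaternary C4 (gem-disubstituent effect), high dilution and a radical inhibitor should secure; the (E)-side-chain diene cannot reach the vinyl group and has no cis allylic hydrogen for such a shift. Buffered HF then cleaves the silyl enol ether and protonates C9 axially from the α-face, anti to the C10 methyl, to give the equatorial (β) side chain, which is also the thermodynamically favoured epimer.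

Step 13
Reactants: 19 tert-butyl 7α-acetoxy-8-oxo-17-norlabda-12E,14-dien-19-oate
Product: 20 tert-butyl 7α-acetoxylabda-8(17),12E,14-trien-19-oate
Conditions: Zn, CH2Br2, TiCl4, THF (reagent aged at 5 °C), then 19, CH2Cl2, 0 °C to rt
Reagents that add atoms: dibromomethane, BrCBr
Why: Zn/CH2Br2/TiCl4 carbonyl methylenation (Takai–Lombardo reaction) is non-basic and ester-tolerant, so the hindered, epimerisable α-acetoxy ketone should be converted into the C8(17) exocyclic methylene without change at C7 or C9.

Step 14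
Reactants: 20 tert-butyl 7α-acetoxylabda-8(17),12E,14-trien-19-oate
Product: 22 7α-acetoxylabda-8(17),12E,14-trien-19-oic acid (CNP0135450.1), via trimethylsilyl ester 21 (not isolated)
Conditions: TMSOTf, 2,6-lutidine, CH2Cl2, 0 °C; then pH 7 buffer
Reagents that add atoms: trimethylsilyl trifluoromethanesulfonate, C[Si](C)(C)OS(=O)(=O)C(F)(F)F (silicon is retained only in 21)
Why: Silyl triflate with 2,6-lutidine cleaves tert-butyl esters by O-silylation and loss of isobutene under non-protic conditions that should spare the allylic acetate and the dienes, and the silyl ester is hydrolysed on work-up.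

Compound list
1 | tert-butyl methacrylate | C=C(C)C(=O)OC(C)(C)C | starting material
2 | diethyl prop-2-en-1-yl phosphate | C=CCOP(=O)(OCC)OCC | starting material
3 | tert-butyl (2E)-4-[(diethoxyphosphoryl)oxy]-2-methylbut-2-enoate | CCOP(=O)(OCC)OC/C=C(\C)C(=O)OC(C)(C)C | intermediate
4 | ethyl 4-iodobutanoate | CCOC(=O)CCCI | starting material
5 | bis(4-ethoxy-4-oxobutyl)zinc (not isolated) | CCOC(=O)CCC[Zn]CCCC(=O)OCC | intermediate
6 | 1-tert-butyl 6-ethyl (2S)-2-ethenyl-2-methylhexanedioate | CCOC(=O)CCC[C@](C=C)(C)C(=O)OC(C)(C)C | intermediate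
7 | methyl acetate | COC(C)=O | starting material
8 | 1-tert-butyl 8-methyl (2S)-2-ethenyl-2-methyl-6-oxooctanedioate | COC(=O)CC(=O)CCC[C@](C=C)(C)C(=O)OC(C)(C)C | intermediate
9 | (2E)-3-methylpent-2-en-4-yn-1-ol | C#C/C(C)=C/CO | starting material
10 | (2E)-3-methylpenta-2,4-dien-1-ol | C=C/C(C)=C/CO | intermediate
11 | (2E)-1-bromo-3-methylpenta-2,4-diene | C=C/C(C)=C/CBr | intermediate
12 | 1-tert-butyl 8-methyl (2S)-2-ethenyl-2-methyl-7-[(2E)-3-methylpenta-2,4-dien-1-yl]-6-oxooctanedioate (C7 epimers) | COC(=O)C(C/C=C(\C)C=C)C(=O)CCC[C@](C=C)(C)C(=O)OC(C)(C)C | intermediate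
13 | 1-tert-butyl 8-methyl (2S,6Z)-2-ethenyl-2-methyl-7-[(2E)-3-methylpenta-2,4-dien-1-yl]-6-[(trifluoromethanesulfonyl)oxy]oct-6-enedioate | COC(=O)/C(C/C=C(\C)C=C)=C(\OS(=O)(=O)C(F)(F)F)CCC[C@](C=C)(C)C(=O)OC(C)(C)C | intermediate
14 | 1-tert-butyl 8-methyl (2S,6E)-2-ethenyl-2,6-dimethyl-7-[(2E)-3-methylpenta-2,4-dien-1-yl]oct-6-enedioate | COC(=O)/C(C/C=C(\C)C=C)=C(\C)CCC[C@](C=C)(C)C(=O)OC(C)(C)C | intermediate
15 | tert-butyl (2S,6E)-9-chloro-2-ethenyl-2,6-dimethyl-7-[(2E)-3-methylpenta-2,4-dien-1-yl]-8-oxonon-6-enoate | ClCC(=O)/C(C/C=C(\C)C=C)=C(\C)CCC[C@](C=C)(C)C(=O)OC(C)(C)C | intermediate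
16 | tert-butyl (2S,6E)-9-acetoxy-2-ethenyl-2,6-dimethyl-7-[(2E)-3-methylpenta-2,4-dien-1-yl]-8-oxonon-6-enoate | CC(=O)OCC(=O)/C(C/C=C(\C)C=C)=C(\C)CCC[C@](C=C)(C)C(=O)OC(C)(C)C | intermediate
17 | tert-butyl (2S,6E,8Z)-9-acetoxy-8-[(tert-butyldimethylsilyl)oxy]-2-ethenyl-2,6-dimethyl-7-[(2E)-3-methylpenta-2,4-dien-1-yl]nona-6,8-dienoate | CC(=O)O/C=C(O[Si](C)(C)C(C)(C)C)/C(C/C=C(\C)C=C)=C(\C)CCC[C@](C=C)(C)C(=O)OC(C)(C)C | intermediate
18 | tert-butyl 7α-acetoxy-8-[(tert-butyldimethylsilyl)oxy]-17-norlabda-8,12E,14-trien-19-oate (5α-H, 10β-CH3; not isolated) | C=C/C(C)=C/CC1=C(O[Si](C)(C)C(C)(C)C)[C@H](OC(C)=O)C[C@@H]2[C@]1(C)CCC[C@]2(C)C(=O)OC(C)(C)C | intermediate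
19 | tert-butyl 7α-acetoxy-8-oxo-17-norlabda-12E,14-dien-19-oate (9α-H) | C=C/C(C)=C/C[C@H]1C(=O)[C@H](OC(C)=O)C[C@@H]2[C@]1(C)CCC[C@]2(C)C(=O)OC(C)(C)C | intermediate
20 | tert-butyl 7α-acetoxylabda-8(17),12E,14-trien-19-oate | C=C/C(C)=C/C[C@H]1C(=C)[C@H](OC(C)=O)C[C@@H]2[C@]1(C)CCC[C@]2(C)C(=O)OC(C)(C)C | intermediate
21 | trimethylsilyl 7α-acetoxylabda-8(17),12E,14-trien-19-oate (not isolated) | C=C/C(C)=C/C[C@H]1C(=C)[C@H](OC(C)=O)C[C@@H]2[C@]1(C)CCC[C@]2(C)C(=O)O[Si](C)(C)C | intermediate
22 | 7α-acetoxylabda-8(17),12E,14-trien-19-oic acid (CNP0135450.1) | C=C/C(C)=C/C[C@H]1C(=C)[C@H](OC(C)=O)C[C@@H]2[C@]1(C)CCC[C@]2(C)C(=O)O | target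

Total step count: 14. Longest linear sequence: 12 steps (steps 1–3 and 6–14, from tert-butyl methacrylate); steps 4 and 5 form the side-chain branch.

Steps most likely to fail

Step 12. The cycloaddition onto the unactivated vinyl group may be slower than a [1,5]-hydrogen shift from the inside C10 methyl to C7, than acetyl/silyl exchange across the enediol, or than thermal loss of acetic acid. Facial control by C4 may also be incomplete. The fallback sets out from 14 and returns at 19, replacing steps 9 to 12. The ester carbonyl of 14 is methylenated with Cp2Ti(μ-Cl)(μ-CH2)AlMe2 (THF, pyridine, −40 °C to rt) to the 2-methoxy diene F1, whose unsubstituted C7 terminus and lack of an acetate should allow cyclisation at lower temperature (PhMe, 150–160 °C) to the methyl enol ether cycloadduct F2. Mild acid hydrolysis (oxalic acid, wet THF) gives the 7-deoxy ketone F3 with C9 set by the same axial protonation. Kinetic deprotonation at the unhindered C7 (LiN(iPr)2, THF, −78 °C) and oxidation of the enolate with 2-(phenylsulfonyl)-3-phenyloxaziridine from the axial α-face should give the 7α-hydroxy ketone F4. Acetylation (Ac2O, DMAP, pyridine) then gives 19.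

Step 9. The carbenoid may decompose faster than it adds to the hindered, twisted tetrasubstituted enoate, or the tetrahedral adduct may collapse early and take up a second carbenoid. The fallback sets out from 14 and returns at 16, replacing steps 9 and 10. Hydrolysis of the methyl ester (LiOH, THF/MeOH/H2O, 50 °C; the α-quaternary tert-butyl ester should survive) gives the enoic acid F5. 1-Chloro-N,N,2-trimethylprop-1-en-1-amine (CH2Cl2, 0 °C) converts it under neutral conditions into the acid chloride F6. Diazomethane (Et2O, 0 °C) gives the diazoketone F7, and acetolysis (AcOH, 60 °C) gives 16.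

Step 13. Carbonyl addition may be retarded by shielding from the C10 methyl, the C9 side chain and the axial C7 acetate, so that the Lewis-acidic titanium reagent ionises the acetate next to the ketone or the allylic acetate of the product instead. The fallback sets out from 19 and returns at 20. Addition of Me3SiCH2Li in the presence of CeCl3 (THF, −78 °C, cold quench) to the C8 ketone gives the β-hydroxysilane F8 as either C8 epimer. Acid-induced Peterson elimination (HF·pyridine, MeCN, 0 °C) gives the exocyclic methylene of 20 from both epimers.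

Further compounds
F1 | step 12 | 2-methoxy diene: tert-butyl (2S,6E)-2-ethenyl-8-methoxy-2,6-dimethyl-7-[(2E)-3-methylpenta-2,4-dien-1-yl]nona-6,8-dienoate | COC(=C)/C(C/C=C(\C)C=C)=C(\C)CCC[C@](C=C)(C)C(=O)OC(C)(C)C
F2 | step 12 | methyl enol ether cycloadduct: tert-butyl 8-methoxy-17-norlabda-8,12E,14-trien-19-oate | C=C/C(C)=C/CC1=C(OC)CC[C@@H]2[C@]1(C)CCC[C@]2(C)C(=O)OC(C)(C)C
F3 | step 12 | 7-deoxy ketone: tert-butyl 8-oxo-17-norlabda-12E,14-dien-19-oate | C=C/C(C)=C/C[C@H]1C(=O)CC[C@@H]2[C@]1(C)CCC[C@]2(C)C(=O)OC(C)(C)C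
F4 | step 12 | 7α-hydroxy ketone: tert-butyl 7α-hydroxy-8-oxo-17-norlabda-12E,14-dien-19-oate | C=C/C(C)=C/C[C@H]1C(=O)[C@H](O)C[C@@H]2[C@]1(C)CCC[C@]2(C)C(=O)OC(C)(C)C
F5 | step 9 | enoic acid: (2E,7S)-8-tert-butoxy-7-ethenyl-3,7-dimethyl-2-[(2E)-3-methylpenta-2,4-dien-1-yl]-8-oxooct-2-enoic acid | OC(=O)/C(C/C=C(\C)C=C)=C(\C)CCC[C@](C=C)(C)C(=O)OC(C)(C)C
F6 | step 9 | acid chloride: tert-butyl (2S,6E)-8-chloro-2-ethenyl-2,6-dimethyl-7-[(2E)-3-methylpenta-2,4-dien-1-yl]-8-oxooct-6-enoate | ClC(=O)/C(C/C=C(\C)C=C)=C(\C)CCC[C@](C=C)(C)C(=O)OC(C)(C)C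
F7 | step 9 | diazoketone: tert-butyl (2S,6E)-9-diazo-2-ethenyl-2,6-dimethyl-7-[(2E)-3-methylpenta-2,4-dien-1-yl]-8-oxonon-6-enoate | [N-]=[N+]=CC(=O)/C(C/C=C(\C)C=C)=C(\C)CCC[C@](C=C)(C)C(=O)OC(C)(C)C
F8 | step 13 | β-hydroxysilane: tert-butyl 7α-acetoxy-8-hydroxy-17-(trimethylsilyl)labda-12E,14-dien-19-oate (C8 epimers) | C=C/C(C)=C/C[C@H]1C(O)(C[Si](C)(C)C)[C@H](OC(C)=O)C[C@@H]2[C@]1(C)CCC[C@]2(C)C(=O)OC(C)(C)C
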